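**Strategy.** Within the piperidine only C4 and C5 are neighbouring unsubstituted carbons; N1, C2 (methyl), C3 (hydroxyl) and C6 (side chain) are all occupied. The ring is therefore cut at C4–C5 and closed there as a C4=C5 alkene by ring-closing metathesis, after N1 already connects the C2–C3 amino alcohol to C6. That single operation forms the bond and the six-membered ring and leaves C2, C3 and C6 untouched. The precursor is a secondary amine carrying a vinyl group on C6 and a vinyl group on C3, cyclised as its ammonium salt. It is assembled by iridium-catalysed branched allylic amination of a C19 allylic carbonate with a D-alanine-derived silyloxy pentenylamine.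

Key step: step 12

Remark: the (S,S)-cobalt–salen catalyst is taken to leave the (S)-oxirane (step 4) and the (Ra,Rc,Rc)-phosphoramidite to give the (3S)-amine (step 11); if either sense is the opposite, the mirror-image catalyst is used and nothing else changes.

**Step 1**
Reactants: 1 11-bromoundec-1-ene; 2 (S)-propylene oxide
Product: 4 (S)-tetradec-13-en-2-ol, via undec-10-enylmagnesium bromide 3 (not isolated)
Conditions: Mg, THF, rt to 40 °C; then CuI (10 mol%), 2, THF, −30 to 0 °C; H2O/aq NH4Cl
Reagents that add atoms: none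
Why: Copper-catalysed Grignard opening of a terminal epoxide occurs at the unsubstituted CH2, so the stereocentre of (S)-propylene oxide is carried over unchanged as the (S)-carbinol.

**Step 2**
Reactants: 4 (S)-tetradec-13-en-2-ol
Product: 5 (S)-tert-butyldimethyl(tetradec-13-en-2-yloxy)silane
Conditions: TBSCl, imidazole, DMF, rt
Reagents that add atoms: tert-butyldimethylsilyl chloride, CC(C)(C)[Si](C)(C)Cl
Why: Standard silylation of a secondary alcohol, which masks the hydroxyl before the epoxidation, the cobalt-catalysed resolution and the second Grignard step.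

**Step 3**
Reactants: 5 (S)-tert-butyldimethyl(tetradec-13-en-2-yloxy)silane
Product: 6 2-[(11S)-11-(tert-butyldimethylsilyloxy)dodecyl]oxirane (both epimers at the oxirane carbon)
Conditions: mCPBA, NaHCO3, CH2Cl2, 0 °C to rt
Reagents that add atoms: 3-chloroperoxybenzoic acid, OOC(=O)c1cccc(Cl)c1
Why: Prilezhaev epoxidation of the terminal alkene; the remote stereocentre cannot bias the faces, so both oxirane epimers should form and are resolved in step 4.

**Step 4**
Reactants: 6 2-[(11S)-11-(tert-butyldimethylsilyloxy)dodecyl]oxirane (epimer mixture)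
Product: 7 (2S)-2-[(11S)-11-(tert-butyldimethylsilyloxy)dodecyl]oxirane
Conditions: (S,S)-(salen)Co(OAc) (1 mol%; salen = N,N'-bis(3,5-di-tert-butylsalicylidene)cyclohexane-1,2-diamine dianion), H2O (0.55 equiv), THF, 0 °C to rt
Reagents that add atoms: none
Why: Jacobsen hydrolytic kinetic resolution, in which the chiral cobalt–salen catalyst hydrates the (R)-oxirane much faster and leaves the (2S)-epoxide, whose configuration is fixed by the catalyst and not by the remote silyl ether.

**Step 5**
Reactants: 7 (2S)-2-[(11S)-11-(tert-butyldimethylsilyloxy)dodecyl]oxirane; 8 but-3-enylmagnesium bromide (commercial THF solution)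
Product: 9 (6S,17S)-17-(tert-butyldimethylsilyloxy)octadec-1-en-6-ol
Conditions: 8 (1.5 equiv), CuI (10 mol%), THF, −40 to 0 °C; H2O/aq NH4Cl
Reagents that add atoms: none
Why: Copper-catalysed Grignard opening at the terminal oxirane carbon leaves the stereocentre untouched, so it becomes the (6S)-carbinol while the pentenyl terminus is installed.

**Step 6**
Reactants: 9 (6S,17S)-17-(tert-butyldimethylsilyloxy)octadec-1-en-6-ol
Product: 10 (6S,17S)-6,17-bis(tert-butyldimethylsilyloxy)octadec-1-ene
Conditions: TBSOTf, 2,6-lutidine, CH2Cl2, 0 °C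
Reagents that add atoms: tert-butyldimethylsilyl trifluoromethanesulfonate, CC(C)(C)[Si](C)(C)OS(=O)(=O)C(F)(F)F
Why: Silyl triflate with a hindered pyridine base silylates the secondary alcohol rapidly without affecting the alkene or the existing silyl ether.

**Step 7**
Reactants: 10 (6S,17S)-6,17-bis(tert-butyldimethylsilyloxy)octadec-1-ene; 11 allyl methyl carbonate
Product: 12 methyl (2E,7S,18S)-7,18-bis(tert-butyldimethylsilyloxy)nonadec-2-en-1-yl carbonate
Conditions: 11 (4 equiv), second-generation Grubbs catalyst (H2IMes)(PCy3)Cl2Ru=CHPh (3 mol%), CH2Cl2, 40 °C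
Reagents that add atoms: none
Why: Olefin cross-metathesis of a terminal alkene with excess allyl carbonate, driven by loss of ethylene, should give the linear allylic carbonate mainly as the thermodynamically preferred E isomer, with any Z isomer removed by chromatography.

**Step 8**
Reactants: 13 tert-butyl N-[(2R)-1-[methoxy(methyl)amino]-1-oxopropan-2-yl]carbamate (commercial N-Boc-D-alanine Weinreb amide); 14 vinylmagnesium bromide (commercial THF solution)
Product: 15 tert-butyl N-[(2R)-3-oxopent-4-en-2-yl]carbamate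
Conditions: 14 (3 equiv), THF, 0 °C; inverse quench into cold 1 M aq HCl
Reagents that add atoms: none
Why: Weinreb ketone synthesis, in which the magnesium-chelated tetrahedral adduct prevents over-addition, the N-deprotonated carbamate shields the α-centre from enolisation, and the acidic inverse quench protonates the released methoxyamine so that it cannot add to the enone.

**Step 9**
Reactants: 15 tert-butyl N-[(2R)-3-oxopent-4-en-2-yl]carbamate
Product: 16 tert-butyl N-[(2R,3S)-3-hydroxypent-4-en-2-yl]carbamate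
Conditions: LiAlH(OtBu)3, EtOH, −78 °C
Reagents that add atoms: none
Why: 1,2-Reduction of an N-carbamoyl α-amino enone by the bulky hydride in ethanol at low temperature should pass through a chelate-type cyclic arrangement of carbamate and ketone, so hydride reaches the face that gives the anti (2R,3S) amino alcohol.

**Step 10**
Reactants: 16 tert-butyl N-[(2R,3S)-3-hydroxypent-4-en-2-yl]carbamate
Product: 18 (2R,3S)-3-(tert-butyldimethylsilyloxy)pent-4-en-2-amine, via silyl carbamate 17 (not isolated)
Conditions: TBSOTf (2.5 equiv), 2,6-lutidine, CH2Cl2, 0 °C to rt; then K2CO3, MeOH/H2O, rt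
Reagents that add atoms: tert-butyldimethylsilyl trifluoromethanesulfonate, CC(C)(C)[Si](C)(C)OS(=O)(=O)C(F)(F)F
Why: Excess silyl triflate silylates the alcohol and converts the Boc group into a silyl carbamate with loss of 2-methylpropene, and mild basic solvolysis then decarboxylates it to the free amine while the silyl ether survives.

**Step 11**
Reactants: 12 methyl (2E,7S,18S)-7,18-bis(tert-butyldimethylsilyloxy)nonadec-2-en-1-yl carbonate; 18 (2R,3S)-3-(tert-butyldimethylsilyloxy)pent-4-en-2-amine
Product: 19 (3S,7S,18S)-7,18-bis(tert-butyldimethylsilyloxy)-N-[(2R,3S)-3-(tert-butyldimethylsilyloxy)pent-4-en-2-yl]nonadec-1-en-3-amine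
Conditions: [Ir(cod)Cl]2 (2 mol%), (Ra,Rc,Rc)-(1,1'-binaphthalene-2,2'-diyl) N,N-bis(1-phenylethyl)phosphoramidite (4 mol%), 1,5,7-triazabicyclo[4.4.0]dec-5-ene (8 mol%), THF, rt
Reagents that add atoms: none
Why: Iridium-catalysed asymmetric allylic amination, in which the cyclometalated iridium–phosphoramidite complex ionises the linear carbonate to an allyl complex and the primary amine attacks the substituted terminus anti to the metal, giving the branched amine; the ligand selects the allyl face and so sets C3 as S, while the stereocentres of 18 are spectators and the hindered product does not allylate again.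

**Step 12**
Reactants: 19 (3S,7S,18S)-7,18-bis(tert-butyldimethylsilyloxy)-N-[(2R,3S)-3-(tert-butyldimethylsilyloxy)pent-4-en-2-yl]nonadec-1-en-3-amine
Product: 22 (2R,3S,6S)-6-[(4S,15S)-4,15-bis(tert-butyldimethylsilyloxy)hexadecyl]-3-(tert-butyldimethylsilyloxy)-2-methyl-1,2,3,6-tetrahydropyridine, via ammonium tosylate 20 (not isolated), via tetrahydropyridinium tosylate 21 (not isolated)
Conditions: TsOH·H2O (1.0 equiv), CH2Cl2, rt; then second-generation Grubbs catalyst (H2IMes)(PCy3)Cl2Ru=CHPh (5 mol%), CH2Cl2 (5 mM), 40 °C; 1 M aq NaOH wash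
Reagents that add atoms: none
Why: The ruthenium benzylidene undergoes [2+2] cycloaddition with one terminal vinyl group and cycloreversion to a new alkylidene, which then adds across the second vinyl group and cycloreverts again, releasing ethylene and the cyclic alkene through metallacyclobutane intermediates. The closest known reaction type is ring-closing metathesis of ammonium salts of secondary amines that carry one allyl-type and one homoallyl-type substituent on nitrogen, giving 1,2,3,6-tetrahydropyridines. The one ring is closed by intramolecular metathesis of a 1,7-diene, joining C4 and C5 as an endocyclic cis alkene in a six-membered ring. No stereocentre is formed: C2 comes from D-alanine, C3 from step 9 and C6 from step 11, and none of them is a reacting carbon, so all three are carried through unchanged. The step needs cyclisation to outrun oligomerisation and needs nitrogen kept off ruthenium; high dilution and the ease of six-ring formation secure the first, full protonation of the amine as its tosylate secures the second, and the allylic silyl ether is a tolerated spectator.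

**Step 13**
Reactants: 22 (2R,3S,6S)-6-[(4S,15S)-4,15-bis(tert-butyldimethylsilyloxy)hexadecyl]-3-(tert-butyldimethylsilyloxy)-2-methyl-1,2,3,6-tetrahydropyridine
Product: 25 (2R,3S,6S)-6-[(4S,15S)-4,15-dihydroxyhexadecyl]-2-methylpiperidin-3-ol, via saturated silyl-protected piperidine 23 (not isolated), via piperidinium chloride 24 (not isolated)
Conditions: H2 (1 atm), 10% Pd/C, MeOH, rt; filter; HCl (3 M in MeOH), rt; then aq NaOH
Reagents that add atoms: none
Why: Heterogeneous hydrogenation saturates the disubstituted ring alkene without touching any stereocentre, acid-catalysed methanolysis then cleaves all three silyl ethers, and basification releases the free amino triol.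

**Compound list**
1 | 11-bromoundec-1-ene | C=CCCCCCCCCCBr | starting material
2 | (S)-propylene oxide | C[C@H]1CO1 | starting material
3 | undec-10-enylmagnesium bromide | C=CCCCCCCCCC[Mg]Br | intermediate
4 | (S)-tetradec-13-en-2-ol | C[C@H](O)CCCCCCCCCCC=C | intermediate
5 | (S)-tert-butyldimethyl(tetradec-13-en-2-yloxy)silane | C[C@H](O[Si](C)(C)C(C)(C)C)CCCCCCCCCCC=C | intermediate
6 | 2-[(11S)-11-(tert-butyldimethylsilyloxy)dodecyl]oxirane, both epimers at the oxirane carbon | C[C@H](O[Si](C)(C)C(C)(C)C)CCCCCCCCCCC1CO1 | intermediate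
7 | (2S)-2-[(11S)-11-(tert-butyldimethylsilyloxy)dodecyl]oxirane | C[C@H](O[Si](C)(C)C(C)(C)C)CCCCCCCCCC[C@H]1CO1 | intermediate
8 | but-3-enylmagnesium bromide | C=CCC[Mg]Br | starting material
9 | (6S,17S)-17-(tert-butyldimethylsilyloxy)octadec-1-en-6-ol | C[C@H](O[Si](C)(C)C(C)(C)C)CCCCCCCCCC[C@H](O)CCCC=C | intermediate
10 | (6S,17S)-6,17-bis(tert-butyldimethylsilyloxy)octadec-1-ene | C[C@H](O[Si](C)(C)C(C)(C)C)CCCCCCCCCC[C@H](O[Si](C)(C)C(C)(C)C)CCCC=C | intermediate
11 | allyl methyl carbonate | C=CCOC(=O)OC | starting material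
12 | methyl (2E,7S,18S)-7,18-bis(tert-butyldimethylsilyloxy)nonadec-2-en-1-yl carbonate | C[C@H](O[Si](C)(C)C(C)(C)C)CCCCCCCCCC[C@H](O[Si](C)(C)C(C)(C)C)CCC/C=C/COC(=O)OC | intermediate
13 | tert-butyl N-[(2R)-1-[methoxy(methyl)amino]-1-oxopropan-2-yl]carbamate | C[C@@H](NC(=O)OC(C)(C)C)C(=O)N(C)OC | starting material
14 | vinylmagnesium bromide | C=C[Mg]Br | starting material
15 | tert-butyl N-[(2R)-3-oxopent-4-en-2-yl]carbamate | C[C@@H](NC(=O)OC(C)(C)C)C(=O)C=C | intermediate
16 | tert-butyl N-[(2R,3S)-3-hydroxypent-4-en-2-yl]carbamate | C[C@@H](NC(=O)OC(C)(C)C)[C@@H](O)C=C | intermediate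
17 | tert-butyldimethylsilyl N-[(2R,3S)-3-(tert-butyldimethylsilyloxy)pent-4-en-2-yl]carbamate | C[C@@H](NC(=O)O[Si](C)(C)C(C)(C)C)[C@@H](O[Si](C)(C)C(C)(C)C)C=C | intermediate
18 | (2R,3S)-3-(tert-butyldimethylsilyloxy)pent-4-en-2-amine | C[C@@H](N)[C@@H](O[Si](C)(C)C(C)(C)C)C=C | intermediate
19 | (3S,7S,18S)-7,18-bis(tert-butyldimethylsilyloxy)-N-[(2R,3S)-3-(tert-butyldimethylsilyloxy)pent-4-en-2-yl]nonadec-1-en-3-amine | C[C@H](O[Si](C)(C)C(C)(C)C)CCCCCCCCCC[C@H](O[Si](C)(C)C(C)(C)C)CCC[C@@H](C=C)N[C@H](C)[C@@H](O[Si](C)(C)C(C)(C)C)C=C | intermediate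
20 | (3S,7S,18S)-7,18-bis(tert-butyldimethylsilyloxy)-N-[(2R,3S)-3-(tert-butyldimethylsilyloxy)pent-4-en-2-yl]nonadec-1-en-3-aminium 4-methylbenzenesulfonate | C[C@H](O[Si](C)(C)C(C)(C)C)CCCCCCCCCC[C@H](O[Si](C)(C)C(C)(C)C)CCC[C@@H](C=C)[NH2+][C@H](C)[C@@H](O[Si](C)(C)C(C)(C)C)C=C.Cc1ccc(cc1)S(=O)(=O)[O-] | intermediate
21 | (2R,3S,6S)-6-[(4S,15S)-4,15-bis(tert-butyldimethylsilyloxy)hexadecyl]-3-(tert-butyldimethylsilyloxy)-2-methyl-1,2,3,6-tetrahydropyridinium 4-methylbenzenesulfonate | C[C@H](O[Si](C)(C)C(C)(C)C)CCCCCCCCCC[C@H](O[Si](C)(C)C(C)(C)C)CCC[C@H]1C=C[C@H](O[Si](C)(C)C(C)(C)C)[C@@H](C)[NH2+]1.Cc1ccc(cc1)S(=O)(=O)[O-] | intermediate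
22 | (2R,3S,6S)-6-[(4S,15S)-4,15-bis(tert-butyldimethylsilyloxy)hexadecyl]-3-(tert-butyldimethylsilyloxy)-2-methyl-1,2,3,6-tetrahydropyridine | C[C@H](O[Si](C)(C)C(C)(C)C)CCCCCCCCCC[C@H](O[Si](C)(C)C(C)(C)C)CCC[C@H]1C=C[C@H](O[Si](C)(C)C(C)(C)C)[C@@H](C)N1 | intermediate
23 | (2R,3S,6S)-6-[(4S,15S)-4,15-bis(tert-butyldimethylsilyloxy)hexadecyl]-3-(tert-butyldimethylsilyloxy)-2-methylpiperidine | C[C@H](O[Si](C)(C)C(C)(C)C)CCCCCCCCCC[C@H](O[Si](C)(C)C(C)(C)C)CCC[C@H]1CC[C@H](O[Si](C)(C)C(C)(C)C)[C@@H](C)N1 | intermediate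
24 | (2R,3S,6S)-6-[(4S,15S)-4,15-dihydroxyhexadecyl]-3-hydroxy-2-methylpiperidinium chloride | C[C@H](O)CCCCCCCCCC[C@H](O)CCC[C@H]1CC[C@H](O)[C@@H](C)[NH2+]1.[Cl-] | intermediate
25 | (2R,3S,6S)-6-[(4S,15S)-4,15-dihydroxyhexadecyl]-2-methylpiperidin-3-ol | C[C@H](O)CCCCCCCCCC[C@H](O)CCC[C@H]1CC[C@H](O)[C@@H](C)N1 | target

**Step count and risk**
Total steps: 13. Longest linear sequence: 10 steps (steps 1–7, 11, 12, 13, from 11-bromoundec-1-ene); the amine branch (steps 8–10) joins at step 11.

Most likely to fail: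

1. Step 12. If the ammonium salt partly dissociates, nitrogen can bind ruthenium, the catalyst dies, and the diene oligomerises or its alkenes migrate instead of closing. The fallback masks nitrogen covalently and cyclises a neutral substrate. It sets out from 19: trifluoroacetic anhydride and pyridine in CH2Cl2 at 0 °C should give N-[(3S,7S,18S)-7,18-bis(tert-butyldimethylsilyloxy)nonadec-1-en-3-yl]-N-[(2R,3S)-3-(tert-butyldimethylsilyloxy)pent-4-en-2-yl]-2,2,2-trifluoroacetamide F1. Ring-closing metathesis with the second-generation Grubbs catalyst (H2IMes)(PCy3)Cl2Ru=CHPh in toluene at 80 °C should then give 1-[(2R,3S,6S)-6-[(4S,15S)-4,15-bis(tert-butyldimethylsilyloxy)hexadecyl]-3-(tert-butyldimethylsilyloxy)-2-methyl-3,6-dihydro-2H-pyridin-1-yl]-2,2,2-trifluoroethan-1-one F2. K2CO3 in aqueous methanol at 50 °C removes the acyl group, and the route is rejoined at 22.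

2. Step 11. The α-branched, β-silyloxy amine may attack the allyl–iridium intermediate too slowly, so that conversion stalls, linear amine grows, or facial control at C3 erodes. The fallback builds the C3 stereocentre by C–C instead of C–N bond formation. It sets out from 10: ozonolysis (O3, CH2Cl2, −78 °C; PPh3) should give (5S,16S)-5,16-bis(tert-butyldimethylsilyloxy)heptadecanal F3. Condensation with amine 18 over MgSO4 in CH2Cl2 should give (1E,5S,16S)-5,16-bis(tert-butyldimethylsilyloxy)-N-[(2R,3S)-3-(tert-butyldimethylsilyloxy)pent-4-en-2-yl]heptadecan-1-imine F4. Addition of the vinylcerium reagent made from 14 and CeCl3 in THF at −78 °C should give 19 together with its C3 epimer, which would be separated by chromatography; the route is rejoined at 19.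

3. Step 9. Hydride delivery may show poor facial selectivity, or conjugate reduction of the vinyl ketone may compete. The fallback sets the carbinol by reagent control on an alkyne. It sets out from 13: lithium (trimethylsilyl)acetylide in THF at −78 °C should give tert-butyl N-[(2R)-3-oxo-5-(trimethylsilyl)pent-4-yn-2-yl]carbamate F5. Asymmetric transfer hydrogenation with RuCl[(R,R)-TsDPEN](p-cymene) in 2-propanol should give tert-butyl N-[(2R,3S)-3-hydroxy-5-(trimethylsilyl)pent-4-yn-2-yl]carbamate F6. K2CO3 in methanol should then give tert-butyl N-[(2R,3S)-3-hydroxypent-4-yn-2-yl]carbamate F7. Semihydrogenation with H2 over Pd/CaCO3 poisoned with Pb(OAc)2 (Lindlar catalyst) and quinoline rejoins the route at 16.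

**Further compounds**
F1 | step 12 | N-[(3S,7S,18S)-7,18-bis(tert-butyldimethylsilyloxy)nonadec-1-en-3-yl]-N-[(2R,3S)-3-(tert-butyldimethylsilyloxy)pent-4-en-2-yl]-2,2,2-trifluoroacetamide | C[C@H](O[Si](C)(C)C(C)(C)C)CCCCCCCCCC[C@H](O[Si](C)(C)C(C)(C)C)CCC[C@@H](C=C)N(C(=O)C(F)(F)F)[C@H](C)[C@@H](O[Si](C)(C)C(C)(C)C)C=C
F2 | step 12 | 1-[(2R,3S,6S)-6-[(4S,15S)-4,15-bis(tert-butyldimethylsilyloxy)hexadecyl]-3-(tert-butyldimethylsilyloxy)-2-methyl-3,6-dihydro-2H-pyridin-1-yl]-2,2,2-trifluoroethan-1-one | C[C@H](O[Si](C)(C)C(C)(C)C)CCCCCCCCCC[C@H](O[Si](C)(C)C(C)(C)C)CCC[C@H]1C=C[C@H](O[Si](C)(C)C(C)(C)C)[C@@H](C)N1C(=O)C(F)(F)F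
F3 | step 11 | (5S,16S)-5,16-bis(tert-butyldimethylsilyloxy)heptadecanal | C[C@H](O[Si](C)(C)C(C)(C)C)CCCCCCCCCC[C@H](O[Si](C)(C)C(C)(C)C)CCCC=O
F4 | step 11 | (1E,5S,16S)-5,16-bis(tert-butyldimethylsilyloxy)-N-[(2R,3S)-3-(tert-butyldimethylsilyloxy)pent-4-en-2-yl]heptadecan-1-imine | C[C@H](O[Si](C)(C)C(C)(C)C)CCCCCCCCCC[C@H](O[Si](C)(C)C(C)(C)C)CCC/C=N/[C@H](C)[C@@H](O[Si](C)(C)C(C)(C)C)C=C
F5 | step 9 | tert-butyl N-[(2R)-3-oxo-5-(trimethylsilyl)pent-4-yn-2-yl]carbamate | C[C@@H](NC(=O)OC(C)(C)C)C(=O)C#C[Si](C)(C)C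
F6 | step 9 | tert-butyl N-[(2R,3S)-3-hydroxy-5-(trimethylsilyl)pent-4-yn-2-yl]carbamate | C[C@@H](NC(=O)OC(C)(C)C)[C@@H](O)C#C[Si](C)(C)C
F7 | step 9 | tert-butyl N-[(2R,3S)-3-hydroxypent-4-yn-2-yl]carbamate | C[C@@H](NC(=O)OC(C)(C)C)[C@@H](O)C#C
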